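The stirred vessel holds Z, on which Q turns into X. Midnight takes its whole Q at the start, while summer, a semi-batch flask, takes the same charge in 4 equal portions, 12 min apart.

in all of them: Z 18 µM
- north: Q 0.25 M (in portions, 4); run made earlier; portions every 12 min
- south-west: Q 0.40 M (in portions, 4); run made earlier; portions every 12 min
- midnight: Q 0.18 M; everything together at the start; time 3.0 h
- summer: Q 0.18 M (in portions, 4); the portions of Q follow each other after 12 min, the first at the start; time 3.0 h

- north (time / min: X / %, Q / %): 8.00: 0.9, 23.1; 15.0: 2.7, 47.7; 25.0: 5.1, 70.1; 40.0: 10.3, 89.4; 60.0: 16.7, 83.1; 120: 33.1, 66.6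
- south-west (time / min: X / %, Q / %): 8.00: 1.3, 23.8; 20.0: 4.0, 46.4; 40.0: 7.8, 92.5; 60.0: 13.0, 87.2; 80.0: 17.5, 83.0; 120: 25.8, 74.0

(scatter of a reading: 0.3 percentage points)

- the earlier runs were read with a standard deviation of 0.3 percentage points

* which of the two ends with the higher amount of X, in percent of the Q charged ("neither" if they lie within 2 percentage points) (midnight / summer / neither)
* X at the end, in percent of the Q charged, midnight
* X at the end, in percent of the Q charged, summer

Averaged over its portions, the charge of summer arrives 18.0 min late, and this mean dosing delay is the quantity to carry. The staircase of arrivals is replaced by its mean, so summer is read as midnight started that much later, and the gap at the end is the delay times the slope of the X curve.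

Over a stretch of 60.0 min, X would have to rise by less than 6.7 points for the two flasks to count as equal in this reckoning. After its dosing, the north run rose by 16 points between 60.0 min and 120 min, more than that. The south-west run rose by 13 points over the same stretch, also more.

The north slope gives a gap of 4.9 points. The error of this mean lies in the bend of the curve, so two other slopes are tried: the earlier north stretch from 40.0 min to 60.0 min gives 5.8 points, and the south-west slope gives 3.8 points. Both stay above 2 points. The reckoning here commits to the north figure, with midnight as the answer to the first question; the north charge stands 0.0700 M from this charge, the south-west charge 0.220 M.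

The forecast sets midnight at 55% and summer at 51.5%, a narrower gap of 3.5 points than the one reckoned here, and says “Batch should win, modestly”.

The flask gives 55.9% for midnight and 50.7% for summer, a gap of 5.2 points, from these steps:

    2 Z ⇌ E (K = 18000 M⁻¹, k = 28000 M⁻¹ min⁻¹)
    L → Z + X (k = 79.0 min⁻¹)
    Z → J (k = 0.00840 min⁻¹)
    Q + Z ⇌ L (K = 11.0 M⁻¹, k = 16000 M⁻¹ min⁻¹)

At 3.00 h, J holds 46.4% of the catalyst charged in midnight and 47.5% in summer. Midnight's own X rises from 34.9% at 1.50 h to 55.9% at 3.00 h, and over the delay of 18.0 min that slope gives 4.2 points.

Readings and results are calculated on assumed constants; scatter was added.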